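The target is cut at the C1–C2 bond of ring A. C2, the carbon that carries the diaryl ether oxygen, sits between C1 (OH) and C3 (Br), which is the 2-position of a cyclohexane-1,3-dione whose two equivalent carbonyl carbons can later diverge into C1–OH and C3–Br. An intramolecular Claisen condensation of the open-chain δ-keto ester methyl 6-(2,4-dibromophenoxy)-5-oxohexanoate, with the ether oxygen already in place, closes ring A as its saturated dione in one operation. The dione is then converted into the 3-bromo enone, aromatised as the aryl acetate, brominated at C5 by sterically governed C–H borylation/bromodeboronation, and deacetylated. The target has no stereocentre.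

Key step: step 3

Remark on the chemistry: ring A is numbered C1 (OH), C2 (aryloxy), C3 (Br), C5 (Br), and ring B is the 2,4-dibromophenyl ring. Dione 7 is drawn as the diketone although it should exist largely as its enol. The last bromine is placed by C–H borylation because electrophilic bromination of the aryl acetate could also attack ring B ortho to the ether oxygen.

Step 1
Reactants: 1 methyl 5-chloro-5-oxopentanoate; 2 (trimethylsilyl)diazomethane
Product: 4 methyl 6-bromo-5-oxohexanoate, via methyl 6-diazo-5-oxohexanoate 3 (not isolated)
Conditions: 2 (2 equiv, 2 M in hexanes), THF–MeCN (1:1), 0 °C to rt; then 48% aq HBr, 0 °C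
Reagents that add atoms: hydrogen bromide, Br; (trimethylsilyl)diazomethane 2, C[Si](C)(C)C=[N+]=[N-]
Why: C-acylation of the diazoalkane by the acid chloride with loss of the silyl group should give the α-diazoketone (first stage of an Arndt–Eistert sequence), and C-protonation followed by bromide displacement of N2 gives the bromomethyl ketone, with the methyl ester untouched.

Step 2
Reactants: 4 methyl 6-bromo-5-oxohexanoate; 5 2,4-dibromophenol
Product: 6 methyl 6-(2,4-dibromophenoxy)-5-oxohexanoate
Conditions: K2CO3 (1.5 equiv), acetone, rt
Reagents that add atoms: none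
Why: Williamson ether synthesis, in which the phenoxide should displace the activated primary α-keto bromide by SN2 much faster than carbonate can trigger enolate chemistry; this attaches the ether oxygen without any hindered diaryl ether coupling.

Step 3
Reactants: 6 methyl 6-(2,4-dibromophenoxy)-5-oxohexanoate
Product: 7 2-(2,4-dibromophenoxy)cyclohexane-1,3-dione
Conditions: KOtBu (2.2 equiv), THF, 0 °C to rt (6 added slowly); then 1 M HCl
Reagents that add atoms: none
Why: tert-Butoxide should enolise the ketone reversibly, and the enolate at the aryloxy-bearing carbon C6 (the most acidic C–H of 6) adds to the ester carbonyl C1, the tetrahedral intermediate expelling methoxide to forge the bond that becomes C1–C2 of ring A. The closest known reaction type is the intramolecular Claisen (Dieckmann-type) condensation of 5-oxoalkanoate esters to 2-substituted cyclohexane-1,3-diones. The single ring is closed in a favoured 6-(enolendo)-exo-trig mode. No stereocentre is created, because the new ring carbon C2 is part of an enolised 1,3-dicarbonyl unit. The selectivity needed is regiochemical, closure from C6 and not from the ketone α-carbon C4 or the ester α-carbon C2, and it is secured by ring size, since those enolates could only build four-membered rings and form reversibly. Deprotonation of the acidic 2-aryloxy-1,3-dione by the released alkoxide should make the condensation irreversible, and acidification sets 7 free.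

Step 4
Reactants: 7 2-(2,4-dibromophenoxy)cyclohexane-1,3-dione
Product: 8 3-bromo-2-(2,4-dibromophenoxy)cyclohex-2-en-1-one
Conditions: (COBr)2 (1.2 equiv), DMF (cat.), CH2Cl2, 0 °C to rt
Reagents that add atoms: oxalyl bromide, O=C(Br)C(Br)=O
Why: Vilsmeier-type activation of the enol oxygen followed by bromide addition–elimination should turn the vinylogous acid into the vinylogous acid bromide, and because the dione is symmetric about C2 either carbonyl gives the same product, fixing bromine on the future C3.

Step 5
Reactants: 8 3-bromo-2-(2,4-dibromophenoxy)cyclohex-2-en-1-one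
Product: 10 3-bromo-2-(2,4-dibromophenoxy)phenyl acetate, via cross-conjugated dienyl acetate 9 (not isolated)
Conditions: LiN(SiMe3)2 (1.1 equiv), THF, −78 °C; Ac2O, −78 to 0 °C; solvent exchange to toluene; DDQ (1.3 equiv), rt to 60 °C
Reagents that add atoms: acetic anhydride, CC(=O)OC(C)=O
Why: Kinetic α'-deprotonation of the enone and O-acetylation of the lithium dienolate should give cyclohexadienyl acetate 9, from which DDQ abstracts an allylic hydride and the cation loses a proton to aromatise (enol-acetate trapping followed by quinone dehydrogenation of a cyclohexadiene); a regioisomeric dienyl acetate would converge on the same arene, the silylamide is too weak a base to metalate the dibromoarene, and the phenolic oxygen emerges protected.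

Step 6
Reactants: 10 3-bromo-2-(2,4-dibromophenoxy)phenyl acetate
Product: 12 3,5-dibromo-2-(2,4-dibromophenoxy)phenyl acetate, via aryl pinacol boronate 11 (not isolated)
Conditions: [Ir(OMe)(cod)]2 (1.5 mol%), 4,4'-di-tert-butyl-2,2'-bipyridine (3 mol%), B2pin2 (1.0 equiv), THF, 80 °C; evaporate; CuBr2 (3 equiv), MeOH–H2O (1:1), 80 °C
Reagents that add atoms: copper dibromide, Br[Cu]Br; bis(pinacolato)diboron, CC1(C)OB(OC1(C)C)B1OC(C)(C)C(C)(C)O1 (boron carried only in 11)
Why: Iridium-catalysed aromatic C–H borylation is sterically controlled, and C5 of ring A is the only C–H of 10 without an ortho substituent (all others lie next to Br, OAc or the ether oxygen), so the boronate should form there with the aryl bromides tolerated; copper-mediated bromodeboronation then exchanges boron for bromine at the same carbon.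

Step 7
Reactants: 12 3,5-dibromo-2-(2,4-dibromophenoxy)phenyl acetate
Product: 13 3,5-dibromo-2-(2,4-dibromophenoxy)phenol
Conditions: K2CO3 (cat.), MeOH, rt; dilute HCl work-up
Reagents that add atoms: none
Why: Base-catalysed transesterification of the aryl acetate with methanol should release the phenol, while the aryl bromides and the diaryl ether are inert.

Compound list
1 | methyl 5-chloro-5-oxopentanoate | COC(=O)CCCC(Cl)=O | starting material
2 | (trimethylsilyl)diazomethane | C[Si](C)(C)C=[N+]=[N-] | starting material
3 | methyl 6-diazo-5-oxohexanoate | COC(=O)CCCC(=O)C=[N+]=[N-] | intermediate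
4 | methyl 6-bromo-5-oxohexanoate | COC(=O)CCCC(=O)CBr | intermediate
5 | 2,4-dibromophenol | Oc1ccc(Br)cc1Br | starting material
6 | methyl 6-(2,4-dibromophenoxy)-5-oxohexanoate | COC(=O)CCCC(=O)COc1ccc(Br)cc1Br | intermediate
7 | 2-(2,4-dibromophenoxy)cyclohexane-1,3-dione | O=C1CCCC(=O)C1Oc1ccc(Br)cc1Br | intermediate
8 | 3-bromo-2-(2,4-dibromophenoxy)cyclohex-2-en-1-one | O=C1CCCC(Br)=C1Oc1ccc(Br)cc1Br | intermediate
9 | 5-bromo-6-(2,4-dibromophenoxy)cyclohexa-1,5-dien-1-yl acetate | CC(=O)OC1=CCCC(Br)=C1Oc1ccc(Br)cc1Br | intermediate
10 | 3-bromo-2-(2,4-dibromophenoxy)phenyl acetate | CC(=O)Oc1cccc(Br)c1Oc1ccc(Br)cc1Br | intermediate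
11 | 3-bromo-2-(2,4-dibromophenoxy)-5-(4,4,5,5-tetramethyl-1,3,2-dioxaborolan-2-yl)phenyl acetate | CC(=O)Oc1cc(B2OC(C)(C)C(C)(C)O2)cc(Br)c1Oc1ccc(Br)cc1Br | intermediate
12 | 3,5-dibromo-2-(2,4-dibromophenoxy)phenyl acetate | CC(=O)Oc1cc(Br)cc(Br)c1Oc1ccc(Br)cc1Br | intermediate
13 | 3,5-dibromo-2-(2,4-dibromophenoxy)phenol | Oc1cc(Br)cc(Br)c1Oc1ccc(Br)cc1Br | target

Total step count: 7. Longest linear sequence: 7 steps (1 to 13).

Steps most likely to fail

1. Step 3 (ring closure). What may go wrong: intermolecular aldol or Claisen condensation of the keto ester outrunning cyclisation, or alkoxide-induced degradation of the α-aryloxy ketone before the ring closes. Fallback, setting out from 5 and returning at 7: commercial cyclohexane-1,3-dione undergoes diazo transfer with 4-acetamidobenzenesulfonyl azide and Et3N in MeCN to give 2-diazocyclohexane-1,3-dione F1. Decomposition of F1 with Rh2(OAc)4 (1 mol%) in the presence of 5 (CH2Cl2, reflux) should give 7 by carbenoid O–H insertion into the phenol. The ether bond is then made on a preformed dione ring and no carbocyclisation is needed.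

2. Step 5 (aromatisation). What may go wrong: C- instead of O-acetylation of the dienolate, hydrolysis of the dienyl acetate back to the enone during the solvent switch, or slow hydride abstraction from the electron-poor diene with decomposition. Fallback, setting out from 8 and returning at 10: the lithium enolate of 8 (LiN(SiMe3)2, THF, −78 °C) is selenenylated with PhSeBr to give racemic 3-bromo-2-(2,4-dibromophenoxy)-6-(phenylselanyl)cyclohex-2-en-1-one F2. Oxidation with H2O2 and pyridine in CH2Cl2 at 0 °C gives 3-bromo-2-(2,4-dibromophenoxy)-6-(phenylseleninyl)cyclohex-2-en-1-one F3. Syn-elimination of F3 and tautomerisation of the resulting cyclohexadienone should furnish 3-bromo-2-(2,4-dibromophenoxy)phenol F4, and acetylation (Ac2O, pyridine) returns 10.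

3. Step 6 (C5 bromination). What may go wrong: solvolysis of the acetate in hot aqueous methanolic CuBr2 followed by electrophilic bromination of the freed phenol ortho or para to the hydroxyl, or protodeboronation of the boronate. Fallback, setting out from 10 and returning at 13: methanolysis of 10 to 3-bromo-2-(2,4-dibromophenoxy)phenol F4 (K2CO3, MeOH) and methylation in the same flask (MeI) give 1-bromo-2-(2,4-dibromophenoxy)-3-methoxybenzene F5. The same iridium-catalysed borylation should give 2-[3-bromo-4-(2,4-dibromophenoxy)-5-methoxyphenyl]-4,4,5,5-tetramethyl-1,3,2-dioxaborolane F6. CuBr2 in MeOH–H2O then gives 1,5-dibromo-2-(2,4-dibromophenoxy)-3-methoxybenzene F7, whose methyl ether cannot be lost under these conditions. BBr3 (CH2Cl2, −78 °C to rt) cleaves the methyl ether to 13 directly.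

Further compounds
F1 | step 3 | 2-diazocyclohexane-1,3-dione | O=C1CCCC(=O)C1=[N+]=[N-]
F2 | step 5 | 3-bromo-2-(2,4-dibromophenoxy)-6-(phenylselanyl)cyclohex-2-en-1-one (racemic) | O=C1C([Se]c2ccccc2)CCC(Br)=C1Oc1ccc(Br)cc1Br
F3 | step 5 | 3-bromo-2-(2,4-dibromophenoxy)-6-(phenylseleninyl)cyclohex-2-en-1-one (mixture of stereoisomers) | O=C1C([Se](=O)c2ccccc2)CCC(Br)=C1Oc1ccc(Br)cc1Br
F4 | step 5 | 3-bromo-2-(2,4-dibromophenoxy)phenol | Oc1cccc(Br)c1Oc1ccc(Br)cc1Br
F5 | step 6 | 1-bromo-2-(2,4-dibromophenoxy)-3-methoxybenzene | COc1cccc(Br)c1Oc1ccc(Br)cc1Br
F6 | step 6 | 2-[3-bromo-4-(2,4-dibromophenoxy)-5-methoxyphenyl]-4,4,5,5-tetramethyl-1,3,2-dioxaborolane | COc1cc(B2OC(C)(C)C(C)(C)O2)cc(Br)c1Oc1ccc(Br)cc1Br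
F7 | step 6 | 1,5-dibromo-2-(2,4-dibromophenoxy)-3-methoxybenzene | COc1cc(Br)cc(Br)c1Oc1ccc(Br)cc1Br
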